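I started from one ratio: substrate left over substrate charged, Za and Zb together.

| flask | Za | Zb | Zc | Zd | Ze | remark | time |
|---|---|---|---|---|---|---|---|
| Sunday's | 0.10 M | 0.10 M | 2 equiv | 0.28 mol% | 0.28 mol% | run made earlier |  |
| Tuesday's | 0.10 M | 0.10 M | 2 equiv | 0.44 mol% | 0.28 mol% | run made earlier |  |
| Saturday's | 0.10 M | 0.10 M | 2 equiv | 0.2 mol% | 0.56 mol% | run made earlier |  |
| flask | 0.10 M | 0.10 M | 2.00 equiv | 0.2 mol% | 0.28 mol% |  | 25 min |

The flask has the Zd of Saturday's run and the Ze of Sunday's run. No earlier run changed Zc.

| run | time / min | Zh / % | Zj / % |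
|---|---|---|---|
| Sunday's | 2.00 | 10.0 | 6.1 |
| Sunday's | 6.00 | 17.2 | 8.9 |
| Sunday's | 12.0 | 20.4 | 12.3 |
| Sunday's | 20.0 | 23.2 | 14.8 |
| Sunday's | 25.0 | 27.0 | 13.6 |
| Tuesday's | 2.00 | 12.8 | 4.0 |
| Tuesday's | 4.00 | 16.5 | 9.3 |
| Tuesday's | 8.00 | 22.1 | 13.4 |
| Tuesday's | 12.0 | 25.4 | 14.3 |
| Tuesday's | 25.0 | 29.6 | 17.4 |
| Saturday's | 5.00 | 13.3 | 5.8 |
| Saturday's | 10.0 | 18.4 | 9.1 |
| Saturday's | 15.0 | 19.0 | 10.8 |
| Saturday's | 20.0 | 24.6 | 11.8 |
| Saturday's | 25.0 | 22.7 | 13.9 |

(standard deviation of a reading: 1 percentage point)

In Saturday's run the ratio stood at 63.4 % at 25.0 min, which gave 0.456. I called that number the reach: minus the logarithm of the ratio, the exponent of a pseudo-first-order decay. The reach already takes out substrate use, yet 0.212 of it came by 5.00 min, half of the total. So I read the slowing as loss of catalyst. Saturday's Ze was twice the flask's, but I carried the reach over unchanged and committed to 36.6 %. I also assumed that the rate carries cZc once and that Zd's loss ignores Zc. With the other charges held, I then estimated the reach as proportional to the cZc charged, though no run tested this.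

- Zh and Zj together, in percent of the Za and Zb charged together, at 25 min
- excess of Zh over Zj in the product at 25 min
- whether the exchange between Za and Zb keeps pace with the reaction: how far the product's excess at 25 min gets from its value without exchange to its value with instant exchange (above 80 % keeps pace, below 20 % hardly takes part, else lags behind)

- Zd is single-handed; Za and Zb are mirror images of each other, charged as a racemate, each of them at the stated concentration
- an excess is below zero if the other one leads

The forecast stood slightly lower, at 36 %, with an excess of 29 % and an exchange that hardly takes part. Its ground for the exchange: “The observed decline tracks the no-exchange line”.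

The flask gave 37.6 % and 26.4 %, and its exchange hardly takes part, getting 12 % of the way.

    Zc + Zd + Za → Zd + Zh (k = 39.0 /M²/s)
    Zc + Zd + Zb → Zd + Zj (k = 20.0 /M²/s)
    Za + Ze ⇌ Zb + Ze, rate k3*[Ze]*[Za] forward; the back reaction follows from the equilibrium constant (k = 0.540 /M/s)
    2 Zd → Zg (k = 8.10 /M/s)
    Zd → Zf (k = 1.20 × 10⁻⁴ /s)

The flask's own reach was 0.472, and its Zd stood at 15.3 % of the charge at 25.0 min. The neighbouring flask, with 8.00 equiv of Zc and nothing else changed, held the same 15.3 % of its Zd. So I multiplied the flask's reach by 4.00, which gave 84.9 %. That neighbour reached 85.3 %, kept 78.7 % of its Zc, and its excess stood at 12.5 %.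

The readings are calculated for an exercise, and the scatter is random.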